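Ring B (O, C9–C12), with its C9, C10 and C12 substituents all cis, is read as the oxygen-bridged, dienophile-derived half of a 7-oxanorbornene in which C8 and C13 are the alkene carbons of the furan-derived bridge. One enantioselective Diels–Alder reaction of 3-ethylfuran with 2-bromoacrolein therefore forms C9–C10 and C11–C12 together, fixes the C9/C12 cis relationship and places Br on C10. The formyl group is only an activator and is excised later. Ring-opening cross-metathesis then cleaves C8=C13 and attaches C3–C7, ring A closes by iodoetherification, and the pseudo-mirror C3 and C13 bromides come from one diketone by double reduction and double inversion.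

Key step: step 2

Remark: locants C1–C15 are those of the target chain (C1≡C2, C3–Br … C15H3); ring A is the oxolane O/C4–C7 and ring B the oxolane O/C9–C12. Compounds 1, 3 and 6 and all named reagents are taken as purchasable; 3 is distilled before use.

Step 1
Reactants: 1 3-bromofuran
Product: 2 3-ethylfuran
Conditions: EtMgBr, NiCl2(dppp) (1 mol %), Et2O, 0 °C to reflux; distillation
Reagents that add atoms: ethylmagnesium bromide, CC[Mg]Br
Why: Kumada coupling of a 3-halofuran with an alkyl Grignard reagent under nickel–phosphine catalysis is a reliable sp2–sp3 coupling; no stereocenter is formed.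

Step 2
Reactants: 2 3-ethylfuran; 3 2-bromoacrolein
Product: 4 (1S,2S,4S)-2-bromo-5-ethyl-7-oxabicyclo[2.2.1]hept-5-ene-2-carbaldehyde (CHO exo; Br endo)
Conditions: B-n-butyl-oxazaborolidinone from N-tosyl-(R)-tryptophan and n-BuB(OH)2 (10 mol %), 2 (4 equiv), CH2Cl2, −78 °C; used crude and cold
Reagents that add atoms: none
Why: The boron Lewis acid binds the formyl oxygen of s-cis 3, and 2 adds in a concerted but asynchronous [4+2] cycloaddition in which the C11–C12 bond (to the enal β-carbon) leads the C9–C10 bond. The closest known reaction type is the oxazaborolidinone-catalysed enantioselective Diels–Alder reaction of furan itself with 2-haloacroleins. It closes the cyclohexene ring of the 7-oxanorbornene, and with it ring B (O, C9, C10, C11, C12), in a suprafacial [4+2] mode across furan C2 and C5. C9 and C12 are forced cis by the oxygen bridge and their absolute sense is set by the catalyst, whose indole shields one face of the bound enal (the (R)-tryptophan catalyst is expected to give the (1S,2S,4S) adduct by analogy with cyclopentadiene, and this sense should be confirmed); C10 receives Br endo and CHO exo from the exo-formyl preference of 2-substituted acroleins and is re-set in step 6. The step needs "para" regiochemistry (C10 bonded to the furan carbon remote from ethyl), which the larger HOMO coefficient at the furan carbon next to the ethyl group, paired with the enal β-carbon under Lewis acid activation, should secure. The adduct can revert thermally and is therefore carried cold into step 3.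

Step 3
Reactants: 4 (1S,2S,4S)-2-bromo-5-ethyl-7-oxabicyclo[2.2.1]hept-5-ene-2-carbaldehyde
Product: 5 (1S,2S,4S)-2-bromo-5-ethyl-7-oxabicyclo[2.2.1]hept-5-ene-2-carboxylic acid
Conditions: NaClO2, NaH2PO4, 2-methyl-2-butene, t-BuOH/H2O, 0 °C
Reagents that add atoms: sodium chlorite, [Na+].[O-]Cl=O
Why: Pinnick oxidation converts the hindered, non-enolisable aldehyde into the acid while the scavenger protects the strained alkene; the acid no longer reverts readily and is the handle for radical decarboxylation.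

Step 4
Reactants: 6 (R)-2-(2,2-dimethyl-5-oxo-1,3-dioxolan-4-yl)acetic acid
Product: 8 (5R)-2,2-dimethyl-5-(2-oxobut-3-en-1-yl)-1,3-dioxolan-4-one, via acid chloride 7 (not isolated)
Conditions: (COCl)2, DMF (cat.), CH2Cl2, 0 to 20 °C; then Bu3SnCH=CH2, PdCl2(PPh3)2 (2 mol %), THF, 50 °C
Reagents that add atoms: tributyl(vinyl)stannane, C=C[Sn](CCCC)(CCCC)CCCC
Why: Stille acylation of the acid chloride gives the vinyl ketone under neutral conditions that spare the dioxolanone and the base-sensitive β-oxygenated ketone; the C4 stereocenter comes unchanged from (R)-malic acid.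

Step 5
Reactants: 5 (1S,2S,4S)-2-bromo-5-ethyl-7-oxabicyclo[2.2.1]hept-5-ene-2-carboxylic acid; 8 (5R)-2,2-dimethyl-5-(2-oxobut-3-en-1-yl)-1,3-dioxolan-4-one
Product: 9 (2S,3S,5S)-3-bromo-5-(but-1-en-2-yl)-2-{(1E)-4-[(4R)-2,2-dimethyl-5-oxo-1,3-dioxolan-4-yl]-3-oxobut-1-en-1-yl}oxolane-3-carboxylic acid
Conditions: second-generation Hoveyda–Grubbs catalyst RuCl2(H2IMes)(=CH-C6H4-2-O-i-Pr) (5 mol %), 8 (3 equiv), CH2Cl2, 25 °C
Reagents that add atoms: none
Why: Ring-opening cross-metathesis is driven by strain release; the ruthenium methylidene delivers CH2 to the ethyl-bearing carbon C13 and takes ruthenium onto C8 (no disubstituted carbene), and this alkylidene then couples with the enone to give the (E)-C7=C8 enone and regenerate the methylidene, so C9 and C12 stay untouched and the chain lands on C8.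

Step 6
Reactants: 9 (2S,3S,5S)-3-bromo-5-(but-1-en-2-yl)-2-{(1E)-4-[(4R)-2,2-dimethyl-5-oxo-1,3-dioxolan-4-yl]-3-oxobut-1-en-1-yl}oxolane-3-carboxylic acid
Product: 12 (5R)-5-{(3E)-4-[(2S,3S,5S)-3-bromo-5-(but-1-en-2-yl)oxolan-2-yl]-2-oxobut-3-en-1-yl}-2,2-dimethyl-1,3-dioxolan-4-one, via acid chloride 10 (not isolated), via thiohydroxamate ester 11 (not isolated)
Conditions: (COCl)2, DMF (cat.), CH2Cl2, 0 °C; then sodium 2-pyridinethiolate 1-oxide, DMAP (cat.), t-BuSH (10 equiv), toluene, 15 °C, visible light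
Reagents that add atoms: none
Why: Barton decarboxylation generates the α-bromo C10 radical, which should take hydrogen from the bulky thiol on the ring face opposite to the C9 and C12 side chains, leaving Br cis to both (all-cis ring B, 10S); the high thiol concentration is meant to outrun 3-exo attack on the neighbouring enone.

Step 7
Reactants: 12 (5R)-5-{(3E)-4-[(2S,3S,5S)-3-bromo-5-(but-1-en-2-yl)oxolan-2-yl]-2-oxobut-3-en-1-yl}-2,2-dimethyl-1,3-dioxolan-4-one
Product: 14 (2R,4R,5E)-6-[(2S,3S,5S)-3-bromo-5-(but-1-en-2-yl)oxolan-2-yl]-2,4-dihydroxy-1-(morpholin-4-yl)hex-5-en-1-one, via allylic alcohol 13 (not isolated)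
Conditions: (S)-2-methyl-CBS-oxazaborolidine (0.3 equiv), catecholborane, toluene, −78 °C; MeOH; then morpholine (3 equiv), THF, 20 °C
Reagents that add atoms: morpholine, C1COCCN1
Why: Corey–Bakshi–Shibata reduction of the (E)-enone, with the alkenyl group as the larger substituent, sets (6R) under catalyst control; aminolysis of the activated dioxolanone then frees O4 and gives an amide that, unlike an ester, cannot lactonise onto the C6 hydroxyl (anti-1,3-diol).

Step 8
Reactants: 14 (2R,4R,5E)-6-[(2S,3S,5S)-3-bromo-5-(but-1-en-2-yl)oxolan-2-yl]-2,4-dihydroxy-1-(morpholin-4-yl)hex-5-en-1-one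
Product: 15 [(2R,4R,5S)-5-{(S)-[(2R,3S,5S)-3-bromo-5-(but-1-en-2-yl)oxolan-2-yl]iodomethyl}-4-hydroxyoxolan-2-yl](morpholin-4-yl)methanone
Conditions: I2, NaHCO3, dry MeCN, −20 to 0 °C
Reagents that add atoms: iodine, [I][I]
Why: Kinetic 5-exo iodoetherification by O4; the free allylic C6 hydroxyl directs the iodonium face so that C8 ends cis to O6 at C7, and the anti-diol then makes ring A all-cis. The 1,1-disubstituted alkene has no internal nucleophile, and under dry conditions any O-alkylation of the amide stays reversible.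

Step 9
Reactants: 15 [(2R,4R,5S)-5-{(S)-[(2R,3S,5S)-3-bromo-5-(but-1-en-2-yl)oxolan-2-yl]iodomethyl}-4-hydroxyoxolan-2-yl](morpholin-4-yl)methanone
Product: 16 [(2R,4R,5R)-5-{[(2S,3S,5S)-3-bromo-5-(but-1-en-2-yl)oxolan-2-yl]methyl}-4-hydroxyoxolan-2-yl](morpholin-4-yl)methanone
Conditions: Bu3SnH (1.1 equiv), Et3B (cat.), air, toluene, −20 °C
Reagents that add atoms: none
Why: Radical deiodination; stannyl radicals abstract iodine about two orders of magnitude faster than bromine, so one equivalent should remove the C8 iodide and leave the C10 bromide, and the C8 stereocenter disappears.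

Step 10
Reactants: 16 [(2R,4R,5R)-5-{[(2S,3S,5S)-3-bromo-5-(but-1-en-2-yl)oxolan-2-yl]methyl}-4-hydroxyoxolan-2-yl](morpholin-4-yl)methanone
Product: 17 1-[(2R,4R,5R)-5-{[(2S,3S,5S)-3-bromo-5-(but-1-en-2-yl)oxolan-2-yl]methyl}-4-hydroxyoxolan-2-yl]-3-(trimethylsilyl)prop-2-yn-1-one
Conditions: LiC≡CSiMe3 (2.5 equiv), THF, −78 to −40 °C; aq NH4Cl
Reagents that add atoms: lithium (trimethylsilyl)acetylide, [Li]C#C[Si](C)(C)C
Why: Acyl substitution of a morpholine amide by an alkynyllithium stops at the ketone because the tetrahedral adduct is stable until work-up; the C6 alkoxide is a spectator and the low temperature spares the bromide and the C4 center.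

Step 11
Reactants: 17 1-[(2R,4R,5R)-5-{[(2S,3S,5S)-3-bromo-5-(but-1-en-2-yl)oxolan-2-yl]methyl}-4-hydroxyoxolan-2-yl]-3-(trimethylsilyl)prop-2-yn-1-one
Product: 18 (2R,3R,5R)-2-{[(2S,3S,5S)-3-bromo-5-(but-1-en-2-yl)oxolan-2-yl]methyl}-5-[3-(trimethylsilyl)prop-2-ynoyl]oxolan-3-yl acetate
Conditions: Ac2O, pyridine, DMAP (cat.), CH2Cl2, 0 °C
Reagents that add atoms: acetic anhydride, CC(=O)OC(C)=O
Why: Standard acylation of the only free hydroxyl installs the C6 acetate with retention; mild base and low temperature should not epimerise C4.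

Step 12
Reactants: 18 (2R,3R,5R)-2-{[(2S,3S,5S)-3-bromo-5-(but-1-en-2-yl)oxolan-2-yl]methyl}-5-[3-(trimethylsilyl)prop-2-ynoyl]oxolan-3-yl acetate
Product: 19 (2R,3R,5R)-2-{[(2S,3S,5S)-3-bromo-5-propanoyloxolan-2-yl]methyl}-5-[3-(trimethylsilyl)prop-2-ynoyl]oxolan-3-yl acetate
Conditions: O3, CH2Cl2, −78 °C (indicator end point); then Me2S, −78 to 20 °C; used directly
Reagents that add atoms: ozone, [O-][O+]=O
Why: Ozonolysis cleaves the only alkene, unmasking the C13 ethyl ketone, while the electron-poor silyl alkyne reacts far more slowly; neutral reductive work-up protects the two α-oxygenated ketone centers C4 and C12.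

Step 13
Reactants: 19 (2R,3R,5R)-2-{[(2S,3S,5S)-3-bromo-5-propanoyloxolan-2-yl]methyl}-5-[3-(trimethylsilyl)prop-2-ynoyl]oxolan-3-yl acetate
Product: 20 (2R,3R,5R)-2-({(2S,3S,5S)-3-bromo-5-[(1S)-1-hydroxypropyl]oxolan-2-yl}methyl)-5-[(1R)-1-hydroxy-3-(trimethylsilyl)prop-2-yn-1-yl]oxolan-3-yl acetate
Conditions: LiBH(s-Bu)3 (2.4 equiv), THF, −78 °C; aq NH4Cl
Reagents that add atoms: none
Why: Double Felkin–Anh reduction: the bulky, non-chelating hydride attacks each ketone anti to the adjacent ring C–O bond, so the pseudo-mirror ends give the threo carbinols (3R) and (13S) together; at −78 °C acetate, bromide and the silyl alkyne should survive.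

Step 14
Reactants: 20 (2R,3R,5R)-2-({(2S,3S,5S)-3-bromo-5-[(1S)-1-hydroxypropyl]oxolan-2-yl}methyl)-5-[(1R)-1-hydroxy-3-(trimethylsilyl)prop-2-yn-1-yl]oxolan-3-yl acetate
Product: 21 (2R,3R,5R)-2-({(2S,3S,5S)-3-bromo-5-[(1S)-1-hydroxypropyl]oxolan-2-yl}methyl)-5-[(1R)-1-hydroxyprop-2-yn-1-yl]oxolan-3-yl acetate
Conditions: Bu4NF, AcOH, THF, 0 °C
Reagents that add atoms: none
Why: Buffered fluoride protodesilylation frees the terminal alkyne before any propargylic bromide is present and leaves the acetate in place.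

Step 15
Reactants: 21 (2R,3R,5R)-2-({(2S,3S,5S)-3-bromo-5-[(1S)-1-hydroxypropyl]oxolan-2-yl}methyl)-5-[(1R)-1-hydroxyprop-2-yn-1-yl]oxolan-3-yl acetate
Product: 22 (2R,3R,5R)-5-[(1S)-1-bromoprop-2-yn-1-yl]-2-({(2S,3S,5S)-3-bromo-5-[(1R)-1-bromopropyl]oxolan-2-yl}methyl)oxolan-3-yl acetate
Conditions: CBr4, P(n-C8H17)3, toluene, 0 to 60 °C
Reagents that add atoms: tetrabromomethane, BrC(Br)(Br)Br
Why: Double Appel reaction: each alkoxyphosphonium is displaced by bromide in an SN2 step with inversion, turning (3R) into (3S) and (13S) into (13R).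

Compound list
1 | 3-bromofuran | Brc1ccoc1 | starting material
2 | 3-ethylfuran | CCc1ccoc1 | intermediate
3 | 2-bromoacrolein (2-bromoprop-2-enal) | C=C(Br)C=O | starting material
4 | (1S,2S,4S)-2-bromo-5-ethyl-7-oxabicyclo[2.2.1]hept-5-ene-2-carbaldehyde (CHO exo; Br endo) | C1=C(CC)[C@@H]2C[C@@](Br)(C=O)[C@H]1O2 | intermediate
5 | (1S,2S,4S)-2-bromo-5-ethyl-7-oxabicyclo[2.2.1]hept-5-ene-2-carboxylic acid | C1=C(CC)[C@@H]2C[C@@](Br)(C(=O)O)[C@H]1O2 | intermediate
6 | (R)-2-(2,2-dimethyl-5-oxo-1,3-dioxolan-4-yl)acetic acid (acetonide of (R)-malic acid) | OC(=O)C[C@H]1OC(C)(C)OC1=O | starting material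
7 | (R)-2-(2,2-dimethyl-5-oxo-1,3-dioxolan-4-yl)acetyl chloride | ClC(=O)C[C@H]1OC(C)(C)OC1=O | intermediate
8 | (5R)-2,2-dimethyl-5-(2-oxobut-3-en-1-yl)-1,3-dioxolan-4-one | C=CC(=O)C[C@H]1OC(C)(C)OC1=O | intermediate
9 | (2S,3S,5S)-3-bromo-5-(but-1-en-2-yl)-2-{(1E)-4-[(4R)-2,2-dimethyl-5-oxo-1,3-dioxolan-4-yl]-3-oxobut-1-en-1-yl}oxolane-3-carboxylic acid | O=C(/C=C/[C@@H]1O[C@H](C(=C)CC)C[C@@]1(Br)C(=O)O)C[C@H]2OC(C)(C)OC2=O | intermediate
10 | acid chloride of 9 | O=C(/C=C/[C@@H]1O[C@H](C(=C)CC)C[C@@]1(Br)C(=O)Cl)C[C@H]2OC(C)(C)OC2=O | intermediate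
11 | 2-thioxopyridin-1(2H)-yl ester of 9 (thiohydroxamate ester) | O=C(/C=C/[C@@H]1O[C@H](C(=C)CC)C[C@@]1(Br)C(=O)ON3C=CC=CC3=S)C[C@H]2OC(C)(C)OC2=O | intermediate
12 | (5R)-5-{(3E)-4-[(2S,3S,5S)-3-bromo-5-(but-1-en-2-yl)oxolan-2-yl]-2-oxobut-3-en-1-yl}-2,2-dimethyl-1,3-dioxolan-4-one (ring B all-cis) | O=C(/C=C/[C@@H]1O[C@H](C(=C)CC)C[C@@H]1Br)C[C@H]2OC(C)(C)OC2=O | intermediate
13 | (5R)-5-{(2R,3E)-4-[(2S,3S,5S)-3-bromo-5-(but-1-en-2-yl)oxolan-2-yl]-2-hydroxybut-3-en-1-yl}-2,2-dimethyl-1,3-dioxolan-4-one | O[C@@H](/C=C/[C@@H]1O[C@H](C(=C)CC)C[C@@H]1Br)C[C@H]2OC(C)(C)OC2=O | intermediate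
14 | (2R,4R,5E)-6-[(2S,3S,5S)-3-bromo-5-(but-1-en-2-yl)oxolan-2-yl]-2,4-dihydroxy-1-(morpholin-4-yl)hex-5-en-1-one | O=C(N1CCOCC1)[C@H](O)C[C@@H](O)/C=C/[C@@H]2O[C@H](C(=C)CC)C[C@@H]2Br | intermediate
15 | [(2R,4R,5S)-5-{(S)-[(2R,3S,5S)-3-bromo-5-(but-1-en-2-yl)oxolan-2-yl]iodomethyl}-4-hydroxyoxolan-2-yl](morpholin-4-yl)methanone | O=C(N1CCOCC1)[C@H]2C[C@@H](O)[C@@H]([C@H](I)[C@@H]3O[C@H](C(=C)CC)C[C@@H]3Br)O2 | intermediate
16 | [(2R,4R,5R)-5-{[(2S,3S,5S)-3-bromo-5-(but-1-en-2-yl)oxolan-2-yl]methyl}-4-hydroxyoxolan-2-yl](morpholin-4-yl)methanone | O=C(N1CCOCC1)[C@H]2C[C@@H](O)[C@@H](C[C@@H]3O[C@H](C(=C)CC)C[C@@H]3Br)O2 | intermediate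
17 | 1-[(2R,4R,5R)-5-{[(2S,3S,5S)-3-bromo-5-(but-1-en-2-yl)oxolan-2-yl]methyl}-4-hydroxyoxolan-2-yl]-3-(trimethylsilyl)prop-2-yn-1-one | C[Si](C)(C)C#CC(=O)[C@H]1C[C@@H](O)[C@@H](C[C@@H]2O[C@H](C(=C)CC)C[C@@H]2Br)O1 | intermediate
18 | (2R,3R,5R)-2-{[(2S,3S,5S)-3-bromo-5-(but-1-en-2-yl)oxolan-2-yl]methyl}-5-[3-(trimethylsilyl)prop-2-ynoyl]oxolan-3-yl acetate | C[Si](C)(C)C#CC(=O)[C@H]1C[C@@H](OC(C)=O)[C@@H](C[C@@H]2O[C@H](C(=C)CC)C[C@@H]2Br)O1 | intermediate
19 | (2R,3R,5R)-2-{[(2S,3S,5S)-3-bromo-5-propanoyloxolan-2-yl]methyl}-5-[3-(trimethylsilyl)prop-2-ynoyl]oxolan-3-yl acetate | C[Si](C)(C)C#CC(=O)[C@H]1C[C@@H](OC(C)=O)[C@@H](C[C@@H]2O[C@H](C(=O)CC)C[C@@H]2Br)O1 | intermediate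
20 | (2R,3R,5R)-2-({(2S,3S,5S)-3-bromo-5-[(1S)-1-hydroxypropyl]oxolan-2-yl}methyl)-5-[(1R)-1-hydroxy-3-(trimethylsilyl)prop-2-yn-1-yl]oxolan-3-yl acetate | C[Si](C)(C)C#C[C@@H](O)[C@H]1C[C@@H](OC(C)=O)[C@@H](C[C@@H]2O[C@H]([C@@H](O)CC)C[C@@H]2Br)O1 | intermediate
21 | (2R,3R,5R)-2-({(2S,3S,5S)-3-bromo-5-[(1S)-1-hydroxypropyl]oxolan-2-yl}methyl)-5-[(1R)-1-hydroxyprop-2-yn-1-yl]oxolan-3-yl acetate | C#C[C@@H](O)[C@H]1C[C@@H](OC(C)=O)[C@@H](C[C@@H]2O[C@H]([C@@H](O)CC)C[C@@H]2Br)O1 | intermediate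
22 | (2R,3R,5R)-5-[(1S)-1-bromoprop-2-yn-1-yl]-2-({(2S,3S,5S)-3-bromo-5-[(1R)-1-bromopropyl]oxolan-2-yl}methyl)oxolan-3-yl acetate | C#C[C@H](Br)[C@H]1C[C@@H](OC(C)=O)[C@@H](C[C@@H]2O[C@H]([C@H](Br)CC)C[C@@H]2Br)O1 | target

Total step count: 15. Longest linear sequence: 14 steps (steps 1–3 and 5–15, from 3-bromofuran); step 4 is the one-step side branch.

Steps most likely to fail

Step 2. What may go wrong: loss of facial or "para" control with the more electron-rich 3-ethylfuran, or cycloreversion of the adduct before it is oxidised. Fallback: starting from 2 and 3, the cycloaddition is run with an achiral Lewis acid (BF3·OEt2, CH2Cl2, −78 °C) to give the racemic exo-formyl adduct, racemic 4 F1. Pinnick oxidation gives the racemic acid, racemic 5 F2. This is resolved by crystallisation with one enantiomer of 1-phenylethylamine as the 1-phenylethylammonium salt of the (1S,2S,4S)-acid F3 (the amine enantiomer is chosen so that this salt is the less soluble one). Acidification returns the route at 5.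

Step 6. What may go wrong: hydrogen transfer to the C10 radical from the wrong ring face, or a 1,2-shift of the neighbouring enone-bearing vinyl group through a cyclopropylcarbinyl radical. Fallback: the decarboxylation is moved onto the rigid bicycle, where hydrogen must arrive from the exo face. Starting from 5, N-hydroxypyridine-2-thione and DCC give the 2-thioxopyridin-1(2H)-yl ester of 5 F4, which is photolysed with t-BuSH to (1S,4S,5S)-5-bromo-2-ethyl-7-oxabicyclo[2.2.1]hept-2-ene (Br endo) F5. Ring-opening cross-metathesis of this bromide with 8, under the conditions of step 5, returns the route at 12. The fallback carries its own risk, a homoallyl-type rearrangement of the bicyclic radical.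

Step 15. What may go wrong: participation of the ring oxygens next to C3 and C13 (oxonium formation) leading to retention or ring expansion, and elimination under the phosphonium conditions. Fallback: activation and displacement are separated. Starting from 21, ClCH2SO2Cl and pyridine (CH2Cl2, 0 °C) give the bis(chloromethanesulfonate) of 21 F6, and both sulfonates are displaced by LiBr (THF, 40 °C) in SN2 steps with inversion, returning the route at 22.

Further compounds
F1 | step 2 | racemic 4 (exo-formyl, endo-bromo adduct) | C1=C(CC)[C@@H]2C[C@@](Br)(C=O)[C@H]1O2.C1=C(CC)[C@H]2C[C@](Br)(C=O)[C@@H]1O2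
F2 | step 2 | racemic 5 | C1=C(CC)[C@@H]2C[C@@](Br)(C(=O)O)[C@H]1O2.C1=C(CC)[C@H]2C[C@](Br)(C(=O)O)[C@@H]1O2
F3 | step 2 | 1-phenylethylammonium salt of the (1S,2S,4S)-acid (the structure does not show the hand of the amine) | C1=C(CC)[C@@H]2C[C@@](Br)(C(=O)[O-])[C@H]1O2.CC([NH3+])c1ccccc1
F4 | step 6 | 2-thioxopyridin-1(2H)-yl ester of 5 | C1=C(CC)[C@@H]2C[C@@](Br)(C(=O)ON3C=CC=CC3=S)[C@H]1O2
F5 | step 6 | (1S,4S,5S)-5-bromo-2-ethyl-7-oxabicyclo[2.2.1]hept-2-ene (Br endo) | C1=C(CC)[C@@H]2C[C@H](Br)[C@H]1O2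
F6 | step 15 | bis(chloromethanesulfonate) of 21 | C#C[C@@H](OS(=O)(=O)CCl)[C@H]1C[C@@H](OC(C)=O)[C@@H](C[C@@H]2O[C@H]([C@@H](OS(=O)(=O)CCl)CC)C[C@@H]2Br)O1
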